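At one temperature and over 15 h, I wanted to know which way of mixing the same charge left the most target.

    second substrate + free catalyst ⇌ catalyst intermediate B (K1 = 55 M⁻¹, k1 = 6.0 M⁻¹ min⁻¹)
    partner + catalyst intermediate A → free catalyst + target (k2 = 5.2 M⁻¹ min⁻¹)
    starting material + target → side product (k3 = 0.35 M⁻¹ min⁻¹)
    partner + catalyst intermediate B → free catalyst + second product (k4 = 58 M⁻¹ min⁻¹)
    starting material + free catalyst ⇌ catalyst intermediate A (K5 = 30 M⁻¹, k5 = 4.5 M⁻¹ min⁻¹)

| flask | starting material | second substrate | partner | free catalyst | time | remark |
|---|---|---|---|---|---|---|
| noon | 0.050 M | 0.500 equiv (fed, over 15.0 h) | 0.950 equiv | 10 mol% | 15 h | a stirred flask in which second substrate is dosed at a steady rate over 15.0 h without added volume, worked up at 15 h |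
| autumn | 0.050 M | 0.500 equiv | 0.950 equiv | 10 mol% |  | one stirred flow tank at steady state, fed with the mixture as stated, mean residence time 15 h |
| dawn | 0.050 M | 0.500 equiv | 0.950 equiv | 10 mol% | 15 h | a closed flask charged with all of it at once and left for 15 h |
| winter | 0.050 M | 0.500 equiv | 0.950 equiv (fed, over 15.0 h) | 10 mol% | 15 h | a stirred flask in which partner is dosed at a steady rate over 15.0 h without added volume, worked up at 15 h |

- percentages count the starting material that a species holds: one side product counts as two
- the stated concentrations are those of everything mixed, before any reaction; amounts are the same in each set-up
- the feed brings no volume worth counting
- run time (noon): 15 h

1. the set-up with the highest amount of target at the outlet or at the end, in percent of the starting material put in ("none" if the first two lie within 2 percentage points) (noon / autumn / dawn / winter / none)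
2. amount of target at the outlet or at the end, in percent of the starting material put in, noon
3. amount of target at the outlet or at the end, in percent of the starting material put in, autumn
4. amount of target at the outlet or at the end, in percent of the starting material put in, dawn
5. amount of target at the outlet or at the end, in percent of the starting material put in, winter

I kept a ledger of the partner, the limiting reagent, since turning every molecule of both substrates into target and second product takes 1.50 equivalents of it, more than the 0.950 equiv charged. Following one molecule of starting material, I saw it take one partner on the catalyst and leave as target, and that target could then stay or meet a further starting material and become side product. So a side product held two starting materials but one partner, while a second product held one partner and no starting material. Once starting material and partner were both used up, the books had two lines: target plus side product equalled partner minus second product, and target plus twice the side product equalled starting material. Taking the second line from twice the first, I called the ceiling of the books the target, in percent of starting material, that remains when both are used up and no partner goes to second product: twice the partner charge less the starting material charge, 90.0%. Each mole of second product took two moles of target off it. The ceiling was used up at 0.0225 M of second product, and the charge of second substrate was 0.0250 M, more than that, so in a flask passing its whole second substrate to partner the partner remaining was too little to use up the starting material, and some of it stayed over. At the partner's fork, the constant of step 4 was 11.2 times that of step 2, so I expected dawn near the bottom and put noon, which holds second substrate back, first. My reckoning gave no figures beyond that.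

The forecast named noon as best, with 39% for noon, 9% for autumn, 3.5% for dawn and 18% for winter, on the ground that "Partner cannot serve both substrates".

The simulation gave noon as best, with 32.0% for noon, 8.64% for autumn, 3.26% for dawn and 8.94% for winter.

The target of noon had come to rest: at 15.0 h noon held 0.0145 M of second product, with starting material at 0.0802% and partner at 0%, so the ceiling, less two for each second product, gave 32.0%, and after 150 h target still stood at 32.0%. Dawn had not come to rest: with partner at 0% and starting material at 10.1%, its target went from 3.26% to 0% by 150 h, and its second product of 0.0245 M lay above the 0.0225 M that uses up the ceiling.

In the neighbour of noon with 4 mol% of free catalyst, second product reached 0.0191 M, so the ceiling, less two for each second product, gave 13.7%. That neighbour held 14.4% of target, with 1.6% of its starting material and 0.46% of its partner still there, so its books had not quite closed.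

(All constants were drawn at random within sensible limits; no experiment stands behind them.)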